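Everything rests on cutting the C1–C2 bond of the six-membered carbocycle (C1 chain-bearing tertiary carbinol, C2 ketone, C3=C4 alkene, C5 and C6 secondary carbinols). The C1(OH)–C2(=O) acyloin is read as the product of an intramolecular crossed benzoin: a carbene-bound acyl anion generated at a C2 aldehyde adds to a C1 ketone, closing the ring and creating the quaternary C1 carbinol in one operation. The precursor is an acyclic keto-aldehyde whose C5 and C6 are the threo-diol carbons of L-tartaric acid, locked as a trans-acetonide, with the oleoyl ketone on C6 and a 3-oxopropyl arm on C5. Silyl enol ether dehydrogenation and acid deprotection finish the synthesis.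

Key step: step 10

Remark: the ring numbering C1–C6 above is also used for the corresponding carbons of the acyclic intermediates; diol 14 is carried as both carbinol epimers because that carbon is re-oxidised in step 9.

Step 1
Reactants: 1 1-decyne; 2 1,7-dibromoheptane
Product: 4 1-bromoheptadec-8-yne, via lithium decynide 3 (not isolated)
Conditions: n-BuLi (1.0 equiv), THF, −78 °C; then 2 (3 equiv), DMPU, −78 °C to rt
Reagents that add atoms: none
Why: Deprotonation of the terminal alkyne gives the acetylide, which displaces one bromide in an SN2 alkylation, the excess of 2 keeping double alkylation low; no stereocentre is formed.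

Step 2
Reactants: 4 1-bromoheptadec-8-yne
Product: 5 (Z)-1-bromoheptadec-8-ene
Conditions: H2 (1 atm), Pd/CaCO3 poisoned with Pb(OAc)2 (Lindlar catalyst), quinoline, hexane, rt
Reagents that add atoms: none
Why: Lindlar semi-hydrogenation delivers both hydrogens syn on the poisoned palladium surface, which sets the Z geometry of the chain alkene and should leave the primary bromide untouched.

Step 3
Reactants: 6 dimethyl 2,3-O-isopropylidene-L-tartrate
Product: 7 methyl (4R,5S)-5-(hydroxymethyl)-2,2-dimethyl-1,3-dioxolane-4-carboxylate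
Conditions: NaBH4 (0.55 equiv), MeOH, 0 °C
Reagents that add atoms: none
Why: Borohydride reduction of the α-alkoxy-activated ester can be stopped largely after the first ester of the C2-symmetric diester with a limited hydride charge at low temperature (ester reduction by NaBH4); both stereocentres are carried over unchanged from L-tartrate.

Step 4
Reactants: 7 methyl (4R,5S)-5-(hydroxymethyl)-2,2-dimethyl-1,3-dioxolane-4-carboxylate
Product: 9 methyl (4R,5S)-5-[(E)-3-tert-butoxy-3-oxoprop-1-en-1-yl]-2,2-dimethyl-1,3-dioxolane-4-carboxylate, via aldehyde ester 8 (not isolated)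
Conditions: (COCl)2, DMSO, CH2Cl2, −78 °C; Et3N; then Ph3P=CHCO2t-Bu, −78 °C to rt
Reagents that add atoms: tert-butyl (triphenylphosphoranylidene)acetate, CC(C)(C)OC(=O)C=P(c1ccccc1)(c1ccccc1)c1ccccc1
Why: Swern oxidation gives the sensitive α-alkoxy aldehyde, which is trapped in the same flask by the stabilised ylide in a Wittig olefination that adds C3 and C2; the alkene geometry (mainly E) is irrelevant because it is hydrogenated next, and the trans-dioxolane protects the α-centre against epimerisation.

Step 5
Reactants: 9 methyl (4R,5S)-5-[(E)-3-tert-butoxy-3-oxoprop-1-en-1-yl]-2,2-dimethyl-1,3-dioxolane-4-carboxylate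
Product: 10 methyl (4R,5S)-5-(3-tert-butoxy-3-oxopropyl)-2,2-dimethyl-1,3-dioxolane-4-carboxylate
Conditions: H2 (1 atm), Pd/C, EtOAc, rt
Reagents that add atoms: none
Why: Heterogeneous catalytic hydrogenation saturates the conjugated alkene without touching the esters or the acetonide, and is placed before the chain alkene enters the molecule; the two termini are now differentiated as a methyl and a tert-butyl ester.

Step 6
Reactants: 10 methyl (4R,5S)-5-(3-tert-butoxy-3-oxopropyl)-2,2-dimethyl-1,3-dioxolane-4-carboxylate
Product: 11 tert-butyl 3-[(4S,5R)-5-[methoxy(methyl)carbamoyl]-2,2-dimethyl-1,3-dioxolan-4-yl]propanoate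
Conditions: MeO(Me)NH·HCl (1.5 equiv), i-PrMgCl (3 equiv), THF, −20 °C
Reagents that add atoms: N,O-dimethylhydroxylamine hydrochloride, CNOC.Cl
Why: The chloromagnesium amide of N,O-dimethylhydroxylamine attacks the unhindered, α-oxygen-activated methyl ester far faster than the tert-butyl ester (Weinreb amide formation by ester aminolysis), and the thermodynamically preferred trans-dioxolane keeps the α-centre intact.

Step 7
Reactants: 5 (Z)-1-bromoheptadec-8-ene; 11 tert-butyl 3-[(4S,5R)-5-[methoxy(methyl)carbamoyl]-2,2-dimethyl-1,3-dioxolan-4-yl]propanoate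
Product: 13 tert-butyl 3-[(4S,5R)-2,2-dimethyl-5-[(Z)-octadec-9-enoyl]-1,3-dioxolan-4-yl]propanoate, via Grignard reagent 12 (not isolated)
Conditions: 5, Mg turnings, I2 (cat.), THF, rt; then 11, THF, −20 to 0 °C; aq. NH4Cl
Reagents that add atoms: none
Why: Weinreb ketone synthesis, in which the Grignard reagent adds once to give a magnesium-chelated tetrahedral intermediate that collapses to the ketone only on work-up, while the hindered tert-butyl ester is inert at this temperature; this places the whole seventeen-carbon Z-alkenyl chain on the future C1.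

Step 8
Reactants: 13 tert-butyl 3-[(4S,5R)-2,2-dimethyl-5-[(Z)-octadec-9-enoyl]-1,3-dioxolan-4-yl]propanoate
Product: 14 3-[(4S,5S)-5-[(Z)-1-hydroxyoctadec-9-en-1-yl]-2,2-dimethyl-1,3-dioxolan-4-yl]propan-1-ol (both carbinol epimers)
Conditions: LiAlH4, THF, 0 °C to rt; Fieser work-up
Reagents that add atoms: none
Why: LiAlH4 hydride reduction takes the tert-butyl ester to the primary alcohol and the ketone to the secondary alcohol, the isolated Z-alkene and the acetonide being inert; the epimer mixture at the carbinol is of no consequence since that carbon returns to the ketone in step 9.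

Step 9
Reactants: 14 3-[(4S,5S)-5-[(Z)-1-hydroxyoctadec-9-en-1-yl]-2,2-dimethyl-1,3-dioxolan-4-yl]propan-1-ol
Product: 15 3-[(4S,5R)-2,2-dimethyl-5-[(Z)-octadec-9-enoyl]-1,3-dioxolan-4-yl]propanal
Conditions: (COCl)2 (3 equiv), DMSO (6 equiv), CH2Cl2, −78 °C; Et3N, −78 to 0 °C; used at once
Reagents that add atoms: none
Why: A double Swern oxidation converts the primary and the secondary alcohol together into the C2 aldehyde and the C1 ketone under cold, non-acidic conditions that should preserve the acetonide, the Z-alkene and the α-alkoxy ketone centre C6.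

Step 10
Reactants: 15 3-[(4S,5R)-2,2-dimethyl-5-[(Z)-octadec-9-enoyl]-1,3-dioxolan-4-yl]propanal
Product: 16 5,6-O-isopropylidene-3,4-dihydropleiogenone A [(3aR,4R,7aS)-4-[(Z)-heptadec-8-en-1-yl]-4-hydroxy-2,2-dimethylhexahydro-1,3-benzodioxol-5-one]
Conditions: 2-(pentafluorophenyl)-6,7-dihydro-5H-pyrrolo[2,1-c][1,2,4]triazol-2-ium tetrafluoroborate (15 mol%), i-Pr2NEt (15 mol%), CH2Cl2 (0.02 M), 23 °C, argon
Reagents that add atoms: none
Why: The free triazolylidene adds to the unhindered C2 aldehyde and proton transfer gives the Breslow enaminol, whose nucleophilic C2 attacks the C1 ketone; proton transfer and loss of the carbene then leave the C2 carbonyl and the C1 tertiary carbinol, C1–C2 being the only new skeletal bond. This is the known N-heterocyclic carbene catalysed intramolecular crossed aldehyde–ketone benzoin reaction that gives cyclic tertiary α-ketols. The six-membered carbocycle C1–C6 closes in a 6-exo-trig mode. The new C1 stereocentre is under substrate control: the trans-dioxolane forces O5 and O6 equatorial in a chair-like transition state, the acyl anion equivalent approaches anti to the C6–O bond (polar Felkin–Anh arrangement) and the heptadecenyl chain takes the equatorial site, so the new hydroxyl should end axial and cis to O6 (1R); an aminoindanol-derived chiral triazolium salt of matched sense could reinforce this bias. The step needs the aldehyde alone to become the acyl anion and the ketone alone to accept it, which is secured because a ketone cannot form the enaminol, the C1 ketone is activated by its α-oxygen and is the only carbonyl within reach, and high dilution suppresses aldehyde homo-coupling. The weak amine base and the stability of the trans-disubstituted dioxolane should guard C6 against epimerisation and the aldehyde against aldol closure.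

Step 11
Reactants: 16 5,6-O-isopropylidene-3,4-dihydropleiogenone A
Product: 17 (3aR,4R,7aS)-4-[(Z)-heptadec-8-en-1-yl]-2,2-dimethyl-4,5-bis(trimethylsilyloxy)-3a,4,7,7a-tetrahydro-1,3-benzodioxole (C2–C3 silyl enol ether and C1 silyl ether)
Conditions: TMSOTf (2.5 equiv), Et3N (4 equiv), CH2Cl2, −78 to 0 °C
Reagents that add atoms: trimethylsilyl trifluoromethanesulfonate, C[Si](C)(C)OS(=O)(=O)C(F)(F)F
Why: Soft enolisation with a silyl triflate and an amine base gives the silyl enol ether, which can only form toward C3 because C1 is quaternary, and the same reagent silylates the tertiary hydroxyl (silyl enol ether formation and O-silylation); no stereocentre is affected.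

Step 12
Reactants: 17 the bis(trimethylsilyl) compound
Product: 18 5,6-O-isopropylidene-1-O-trimethylsilylpleiogenone A [(3aR,4R,7aS)-4-[(Z)-heptadec-8-en-1-yl]-2,2-dimethyl-4-(trimethylsilyloxy)-4,7a-dihydro-1,3-benzodioxol-5(3aH)-one]
Conditions: Pd(OAc)2 (1.2 equiv), MeCN, rt
Reagents that add atoms: none
Why: Saegusa–Ito oxidation, in which the silyl enol ether transmetalates to a palladium enolate and β-hydride elimination from C4 gives the C3=C4 enone; the isolated chain alkene cannot enter this pathway and should survive at room temperature.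

Step 13
Reactants: 18 5,6-O-isopropylidene-1-O-trimethylsilylpleiogenone A
Product: 19 pleiogenone A [(4S,5R,6R)-6-[(Z)-heptadec-8-en-1-yl]-4,5,6-trihydroxycyclohex-2-en-1-one]
Conditions: TFA/H2O/THF (1:1:4), 0 °C to rt
Reagents that add atoms: none
Why: Acid-catalysed acetal hydrolysis cleaves the strained trans-fused acetonide at its ketal carbon and removes the trimethylsilyl ether in the same operation, so no bond to C1, C5 or C6 is broken and all three stereocentres are retained.

Compound list
1 | 1-decyne | C#CCCCCCCCC | starting material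
2 | 1,7-dibromoheptane | BrCCCCCCCBr | starting material
3 | lithium dec-1-yn-1-ide | [Li]C#CCCCCCCCC | intermediate
4 | 1-bromoheptadec-8-yne | BrCCCCCCCC#CCCCCCCCC | intermediate
5 | (Z)-1-bromoheptadec-8-ene | BrCCCCCCC/C=C\CCCCCCCC | intermediate
6 | dimethyl 2,3-O-isopropylidene-L-tartrate [dimethyl (4R,5R)-2,2-dimethyl-1,3-dioxolane-4,5-dicarboxylate] | COC(=O)[C@@H]1OC(C)(C)O[C@H]1C(=O)OC | starting material
7 | methyl (4R,5S)-5-(hydroxymethyl)-2,2-dimethyl-1,3-dioxolane-4-carboxylate | COC(=O)[C@@H]1OC(C)(C)O[C@H]1CO | intermediate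
8 | methyl (4R,5R)-5-formyl-2,2-dimethyl-1,3-dioxolane-4-carboxylate | COC(=O)[C@@H]1OC(C)(C)O[C@H]1C=O | intermediate
9 | methyl (4R,5S)-5-[(E)-3-tert-butoxy-3-oxoprop-1-en-1-yl]-2,2-dimethyl-1,3-dioxolane-4-carboxylate | COC(=O)[C@@H]1OC(C)(C)O[C@H]1/C=C/C(=O)OC(C)(C)C | intermediate
10 | methyl (4R,5S)-5-(3-tert-butoxy-3-oxopropyl)-2,2-dimethyl-1,3-dioxolane-4-carboxylate | COC(=O)[C@@H]1OC(C)(C)O[C@H]1CCC(=O)OC(C)(C)C | intermediate
11 | tert-butyl 3-[(4S,5R)-5-[methoxy(methyl)carbamoyl]-2,2-dimethyl-1,3-dioxolan-4-yl]propanoate | CON(C)C(=O)[C@@H]1OC(C)(C)O[C@H]1CCC(=O)OC(C)(C)C | intermediate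
12 | (Z)-heptadec-8-en-1-ylmagnesium bromide | Br[Mg]CCCCCCC/C=C\CCCCCCCC | intermediate
13 | tert-butyl 3-[(4S,5R)-2,2-dimethyl-5-[(Z)-octadec-9-enoyl]-1,3-dioxolan-4-yl]propanoate | CCCCCCCC/C=C\CCCCCCCC(=O)[C@@H]1OC(C)(C)O[C@H]1CCC(=O)OC(C)(C)C | intermediate
14 | 3-[(4S,5S)-5-[(Z)-1-hydroxyoctadec-9-en-1-yl]-2,2-dimethyl-1,3-dioxolan-4-yl]propan-1-ol, both carbinol epimers | CCCCCCCC/C=C\CCCCCCCC(O)[C@@H]1OC(C)(C)O[C@H]1CCCO | intermediate
15 | 3-[(4S,5R)-2,2-dimethyl-5-[(Z)-octadec-9-enoyl]-1,3-dioxolan-4-yl]propanal | O=CCC[C@@H]1OC(C)(C)O[C@H]1C(=O)CCCCCCC/C=C\CCCCCCCC | intermediate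
16 | 5,6-O-isopropylidene-3,4-dihydropleiogenone A [(3aR,4R,7aS)-4-[(Z)-heptadec-8-en-1-yl]-4-hydroxy-2,2-dimethylhexahydro-1,3-benzodioxol-5-one] | CCCCCCCC/C=C\CCCCCCC[C@]1(O)C(=O)CC[C@@H]2OC(C)(C)O[C@@H]12 | intermediate
17 | (3aR,4R,7aS)-4-[(Z)-heptadec-8-en-1-yl]-2,2-dimethyl-4,5-bis(trimethylsilyloxy)-3a,4,7,7a-tetrahydro-1,3-benzodioxole | CCCCCCCC/C=C\CCCCCCC[C@]1(O[Si](C)(C)C)C(O[Si](C)(C)C)=CC[C@@H]2OC(C)(C)O[C@@H]12 | intermediate
18 | 5,6-O-isopropylidene-1-O-trimethylsilylpleiogenone A [(3aR,4R,7aS)-4-[(Z)-heptadec-8-en-1-yl]-2,2-dimethyl-4-(trimethylsilyloxy)-4,7a-dihydro-1,3-benzodioxol-5(3aH)-one] | CCCCCCCC/C=C\CCCCCCC[C@]1(O[Si](C)(C)C)C(=O)C=C[C@@H]2OC(C)(C)O[C@@H]12 | intermediate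
19 | pleiogenone A [(4S,5R,6R)-6-[(Z)-heptadec-8-en-1-yl]-4,5,6-trihydroxycyclohex-2-en-1-one] | CCCCCCCC/C=C\CCCCCCC[C@]1(O)C(=O)C=C[C@H](O)[C@H]1O | target

Total step count: 13. Longest linear sequence: 11 steps (6 to 19, steps 3–13); the chain branch (steps 1–2) joins at step 7.

Steps most likely to fail

Step 10 (key step). The acyl anion equivalent may discriminate poorly between the two faces of the C1 ketone, or base-triggered aldol closure of C3 onto C1 may outrun carbene catalysis. The fallback sets out from 15 and returns at 16. A reductive ketyl–carbonyl (pinacol) cyclisation of 15 with SmI2 (THF, t-BuOH, −78 °C) is non-basic, and trivalent samarium bridging both oxygens in a chair with the chain equatorial should give the cis-1,2-diol (3aR,4S,5S,7aS)-4-[(Z)-heptadec-8-en-1-yl]-2,2-dimethylhexahydro-1,3-benzodioxole-4,5-diol F1. Parikh–Doering oxidation of its secondary C2 hydroxyl (SO3·pyridine, DMSO, i-Pr2NEt, CH2Cl2, 0 °C) would then give 16; the C2 configuration of the diol is irrelevant.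

Step 12. Palladium hydride released after β-hydride elimination may isomerise or shift the remote Z-alkene, or the enol ether may simply be protodesilylated back to the ketone. The fallback sets out from 17 and returns at 18. Selenenylation of the silyl enol ether with PhSeCl (CH2Cl2, −78 °C), which reacts with the enol ether far faster than with the isolated alkene, should give the α-selanyl ketone (3aR,4R,7aS)-4-[(Z)-heptadec-8-en-1-yl]-2,2-dimethyl-6-(phenylselanyl)-4-(trimethylsilyloxy)hexahydro-1,3-benzodioxol-5-one F2 (both C3 epimers). Oxidation with H2O2/pyridine (CH2Cl2, 0 °C) gives the corresponding selenoxide, the 6-(phenylseleninyl) ketone F3, whose syn-elimination toward C4 delivers 18.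

Step 3. Over-reduction to the threitol acetonide and statistical mixing of diester, hydroxy ester and diol may erode the material supply. The fallback sets out from 6 and returns at 7. Monosaponification with KOH (1 equiv, MeOH, rt) gives (4R,5R)-5-(methoxycarbonyl)-2,2-dimethyl-1,3-dioxolane-4-carboxylic acid F4, and chemoselective reduction of the carboxylic acid with BH3·SMe2 (THF, 0 °C), which spares the ester, gives 7.

Further compounds
F1 | step 10 | (3aR,4S,5S,7aS)-4-[(Z)-heptadec-8-en-1-yl]-2,2-dimethylhexahydro-1,3-benzodioxole-4,5-diol | CCCCCCCC/C=C\CCCCCCC[C@]1(O)[C@@H](O)CC[C@@H]2OC(C)(C)O[C@@H]12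
F2 | step 12 | (3aR,4R,7aS)-4-[(Z)-heptadec-8-en-1-yl]-2,2-dimethyl-6-(phenylselanyl)-4-(trimethylsilyloxy)hexahydro-1,3-benzodioxol-5-one, both C3 epimers | CCCCCCCC/C=C\CCCCCCC[C@]1(O[Si](C)(C)C)C(=O)C([Se]c3ccccc3)C[C@@H]2OC(C)(C)O[C@@H]12
F3 | step 12 | (3aR,4R,7aS)-4-[(Z)-heptadec-8-en-1-yl]-2,2-dimethyl-6-(phenylseleninyl)-4-(trimethylsilyloxy)hexahydro-1,3-benzodioxol-5-one | CCCCCCCC/C=C\CCCCCCC[C@]1(O[Si](C)(C)C)C(=O)C([Se](=O)c3ccccc3)C[C@@H]2OC(C)(C)O[C@@H]12
F4 | step 3 | (4R,5R)-5-(methoxycarbonyl)-2,2-dimethyl-1,3-dioxolane-4-carboxylic acid | COC(=O)[C@@H]1OC(C)(C)O[C@H]1C(=O)O
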